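(The runs are calculated with constants of no real substance, noise included.)

By the last readings, G falls twice as fast in the west run as in the north-west run, on twice the J.

all flasks: G 0.33 M

| charge | J | remark | time |
|---|---|---|---|
| north-west | 0.53 M | run made earlier |  |
| west | 1.1 M | run made earlier |  |
| winter | 0.400 M |  | 25 h |
| noon | 0.790 M |  | 25 h |

- north-west (time / h: G / %, X / %): 3.00: 97, 8; 6.00: 86, 16; 10.0: 80, 18; 12.0: 77, 19
- west (time / h: G / %, X / %): 1.00: 91, 3; 2.50: 89, 12; 5.00: 76, 20; 12.0: 60, 33

(readings scatter by 2 percentage points)



- part of the G that has reacted at the end, winter
- part of the G that has reacted at the end, noon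
- what raising the concentration of J from its lowest to its highest value here does to the part of the G that has reacted (changes below 5 percentage points count as none) (it rises / it falls / no change)

From the last readings, the time constant of G is 45.9 h in the north-west run and 23.5 h in the west run. Each multiplied by its J gives a mean reading of 1510 M·min, and this product, the time constant of G times the J charged, is what I carry. Dividing it by the J of a flask gives a pseudo-first-order time constant: 62.7 h for winter and 31.8 h for noon. Over 25 h that means 32.9% reacted in winter and 54.5% at noon, a rise of 22 percentage points against the margin of 5 points. I hold J at its charge here, though it is used up with G, so I take both figures as somewhat high.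

The forecast gives 30% for winter and 50% for noon, lower than mine, says of the part reacted with more J that it rises, and notes that “J is not in large excess, especially in winter, so its consumption matters”.

The flasks give 28.2% reacted in winter and 47.7% at noon, and with more J the part reacted it rises, by 20 points, so the forecast holds.

    L + J → E + D (k = 0.130 M⁻¹ h⁻¹)
    X + J → E + L (k = 0.0500 M⁻¹ h⁻¹)
    G + J → E + X (k = 0.0480 M⁻¹ h⁻¹)
    E + J ⇌ Q, settled at all times (K = 240 M⁻¹)

At 25.0 h winter keeps 44.7% of its J unbound, less than the 71.8% of its G, whereas I held J at its charge. One more flask, like winter but with 1.6 M of J, gets from the carried product a time constant of 15.7 h, shorter than the 25 h it runs, and so 79.7% reacted. That flask gives 72.8% reacted, with 43.7% of its J left unbound at 25.0 h. Of its G charge, 34.5% then stands as X and 25.7% as D.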